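## Retrosynthetic overview

1. Labels: ring A is the benzofuran benzo ring and ring B is the other fused resorcinol ring. C2/C3 are the dihydrofuran CH(Ar)O/CH, and Ca/Cb are the ArCH/CH2 of the seven-membered ring. The target is (2S,3S,CaS): C2-aryl trans to ring B, Ca-aryl cis to C3–H. The biomimetic closure (ε-viniferin, Ca–ring B bond formed last) is deliberately avoided.
2. The last C–C bond is Ca–aryl, made by intermolecular Friedel–Crafts hydroarylation of a tetracyclic Ca=Cb alkene with anisole on its convex face. This sets Ca, the same acid equilibrates C2 to trans, and global demethylation follows.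
3. The key step forms the dihydrofuran (C2–C3 bond) by enantioselective Rh(II) donor/donor-carbene 1,5-C–H insertion into a PMB ether. The carbene carbon is C5 of an achiral dibenzotropone-derived diazo compound, and this step sets C3 absolutely.
4. The dibenzotropone comes from intramolecular Friedel–Crafts acylation of a bibenzyl-2-carboxylic acid, DDQ dehydrogenation, and chelation-controlled OMe→OPMB exchange. The bibenzyl comes from a B-alkyl Suzuki coupling.
5. Ring order: seven-membered carbocycle first, dihydrofuran second, pendant Ca-aryl attached last.

Assumption: the sense of induction of Rh2(PTAD)4 on this unprecedented cyclic carbene cannot be predicted with certainty. The S-antipode is written, and the equally available R-antipode is used if the first run gives ent-13.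

## Route

**Step 1**
Reactants: 1, methyl 3,5-dimethoxybenzoate
Product: 2, methyl 2-iodo-3,5-dimethoxybenzoate
Conditions: NIS, TFA (cat.), MeCN, rt
Reagents that add atoms: N-iodosuccinimide, O=C1CCC(=O)N1I
Why: Electrophilic aromatic iodination goes to C2, which is para to one OMe and ortho to the other, rather than to the more hindered C4 between the two OMe groups.

**Step 2**
Reactants: 2, methyl 2-iodo-3,5-dimethoxybenzoate; 3, 3,5-dimethoxystyrene
Product: 4, methyl 2-[2-(3,5-dimethoxyphenyl)ethyl]-3,5-dimethoxybenzoate
Conditions: 3, 9-BBN, THF, 0 °C→rt; then 2, Pd(dppf)Cl2 (5 mol%), Cs2CO3, DMF/H2O, 60 °C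
Reagents that add atoms: none beyond reactants 2 and 3 (9-BBN contributes only H)
Why: Anti-Markovnikov hydroboration followed by B-alkyl Suzuki–Miyaura coupling gives the bibenzyl directly at the saturated oxidation level and tolerates the ester and the di-ortho-substituted iodide.

**Step 3**
Reactants: 4
Product: 5, 2-[2-(3,5-dimethoxyphenyl)ethyl]-3,5-dimethoxybenzoic acid
Conditions: LiOH, THF/MeOH/H2O, 60 °C; then HCl
Reagents that add atoms: lithium hydroxide/water, [Li+].[OH-] / O
Why: This is an ordinary saponification of a mono-ortho-substituted benzoate, and the aryl methyl ethers are inert.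

**Step 4**
Reactants: 5
Product: 6, 1,3,6,8-tetramethoxy-10,11-dihydro-5H-dibenzo[a,d][7]annulen-5-one (C5 = future C3, C11 = Ca, C10 = Cb; 1,3-OMe on ring B, 6,8-OMe on ring A)
Conditions: TFAA, CH2Cl2, 0 °C→rt
Reagents that add atoms: none
Why: Intramolecular Friedel–Crafts acylation via the mixed anhydride closes the seven-membered ring as one regioisomer, because the two ring A positions ortho to the tether are equivalent and each is ortho/para to OMe.

**Step 5**
Reactants: 6
Product: 7, 1,3,6,8-tetramethoxy-5H-dibenzo[a,d][7]annulen-5-one (Ca=Cb alkene)
Conditions: DDQ (2 equiv), 1,4-dioxane, 100 °C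
Reagents that add atoms: none
Why: DDQ benzylic dehydrogenation (the reaction type that turns 4,4'-dimethoxybibenzyl into the stilbene) abstracts hydride from Ca–H, whose cation has ortho and para OMe on ring B, and it is done here because no PMB ether, phenol or dihydrofuran is yet present.

**Step 6**
Reactants: 7
Product: 8, 6-hydroxy-1,3,8-trimethoxy-5H-dibenzo[a,d][7]annulen-5-one
Conditions: BCl3 (1.2 equiv), CH2Cl2, −78→0 °C
Reagents that add atoms: none
Why: Chelation-controlled demethylation cleaves only the one OMe that can form a six-membered boron chelate with the C5 carbonyl, leaving the other three ethers and the alkene untouched.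

**Step 7**
Reactants: 8; 9, 4-methoxybenzyl chloride
Product: 10, 1,3,8-trimethoxy-6-[(4-methoxyphenyl)methoxy]-5H-dibenzo[a,d][7]annulen-5-one
Conditions: 9, K2CO3, TBAI (cat.), DMF, 60 °C
Reagents that add atoms: 4-methoxybenzyl chloride, COc1ccc(CCl)cc1
Why: Williamson etherification of the chelated phenol installs a PMB group that serves as the future C2 carbon and its aryl ring rather than as a protecting group.

**Step 8**
Reactants: 10
Product: 11, the C5 hydrazone of 10 (C=N geometry irrelevant)
Conditions: N2H4·H2O (excess), AcOH (cat.), n-BuOH, 120 °C, sealed tube, Ar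
Reagents that add atoms: hydrazine, NN
Why: Hydrazone condensation on a hindered, donor-deactivated diaryl ketone needs excess hydrazine, acid catalysis and heat, and argon excludes diimide formation that would reduce Ca=Cb.

**Step 9**
Reactants: 11
Product: 12, 5-diazo-1,3,8-trimethoxy-6-[(4-methoxyphenyl)methoxy]-5H-dibenzo[a,d][7]annulene
Conditions: MnO2 (10 equiv), CH2Cl2, 0 °C→rt; filter through Celite, use directly
Reagents that add atoms: none
Why: MnO2 dehydrogenation of a diaryl ketone hydrazone gives the diaryldiazomethane, ring-fused members of this class are isolable, and MnO2 leaves the ethers and the stilbene-type alkene alone.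

**Step 10 (key step)**
Reactants: 12
Product: 13, (1S,16R)-4,6,12-trimethoxy-16-(4-methoxyphenyl)-15-oxatetracyclo[8.6.1.0^2,7.0^14,17]heptadeca-2(7),3,5,8,10(17),11,13-heptaene. This is the tetracyclic Ca=Cb alkene with a cis-dihydrofuran: C3 = S, C2 = R, and H-2 and H-3 on the same face.
Conditions: Rh2(S-PTAD)4 (1 mol%), CH2Cl2, 0 °C→rt, slow addition of 12
Reagents that add atoms: none
Why: Proposed new method: this extends the Rh2(PTAD)4-catalysed enantioselective 1,5-C–H insertion of donor/donor diaryl carbenes into benzylic ether C–H bonds (established for acyclic 2-benzyloxybenzophenone-derived diazo compounds, which give cis-2,3-diaryl-dihydrobenzofurans) to a carbene carbon embedded in a dibenzocycloheptatriene, where the chiral pocket selects one face of the boat-shaped carbene for hydride transfer from one enantiotopic PMB C–H (sets C3 = S, H pseudo-axial) and the oxocarbenium/Rh–alkyl pair collapses to the C2–C3 bond (kinetically cis), transannular cyclopropanation is geometrically impossible, tropylium-type stabilisation may slow the reaction, and any trans isomer formed carries the same C3 configuration and converges in step 11.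

**Step 11**
Reactants: 13; 14, anisole
Product: 15, (1S,8S,16S)-4,6,12-trimethoxy-8,16-bis(4-methoxyphenyl)-15-oxatetracyclo[8.6.1.0^2,7.0^14,17]heptadeca-2(7),3,5,10(17),11,13-hexaene (ampelopsin B pentamethyl ether; 2S,3S,CaS)
Conditions: 14 (20 equiv), TFA/CH2Cl2 (1:4), 0 °C→rt
Reagents that add atoms: anisole, COc1ccccc1
Why: In this Friedel–Crafts hydroarylation, protonation at Cb gives the only stabilised cation (Ca, 2,4-dimethoxybenzyl type; the ring A oxygens are meta to Cb), the C3 stereocentre locks the molecule into a roof shape whose concave face is blocked by ring A so anisole attacks para from the convex face cis to C3–H (Ca = S), and the same acid reversibly ionises the p-methoxybenzylic C2–O bond so C2 equilibrates to the trans (2S) isomer without touching C3.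

**Step 12**
Reactants: 15
Product: 16, ampelopsin B, (1S,8S,16S)-8,16-bis(4-hydroxyphenyl)-15-oxatetracyclo[8.6.1.0^2,7.0^14,17]heptadeca-2(7),3,5,10(17),11,13-hexaene-4,6,12-triol
Conditions: BBr3 (15 equiv), CH2Cl2, −78 °C→rt; MeOH/H2O quench
Reagents that add atoms: none
Why: BBr3 cleaves the five aryl methyl ethers, no alkene remains to trigger cationic rearrangement, any transient opening of C2–O can only reclose to the favoured trans ring, and C3 and Ca are non-ionisable C–H centres, so all three configurations are retained.

Stereocentre ledger:
- C3 is set in step 10 under catalyst control.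
- Ca is set in step 11 by substrate control (convex face).
- C2 is set in step 11 by thermodynamic control (trans to ring B).

## Compound list

| No. | Name | SMILES | Role |
|---|---|---|---|
| 1 | methyl 3,5-dimethoxybenzoate | COC(=O)c1cc(OC)cc(OC)c1 | starting material |
| 2 | methyl 2-iodo-3,5-dimethoxybenzoate | COC(=O)c1cc(OC)cc(OC)c1I | intermediate |
| 3 | 3,5-dimethoxystyrene | C=Cc1cc(OC)cc(OC)c1 | starting material |
| 4 | methyl 2-[2-(3,5-dimethoxyphenyl)ethyl]-3,5-dimethoxybenzoate | COC(=O)c1cc(OC)cc(OC)c1CCc1cc(OC)cc(OC)c1 | intermediate |
| 5 | 2-[2-(3,5-dimethoxyphenyl)ethyl]-3,5-dimethoxybenzoic acid | OC(=O)c1cc(OC)cc(OC)c1CCc1cc(OC)cc(OC)c1 | intermediate |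
| 6 | 1,3,6,8-tetramethoxy-10,11-dihydro-5H-dibenzo[a,d][7]annulen-5-one | O=C1c2cc(OC)cc(OC)c2CCc2cc(OC)cc(OC)c21 | intermediate |
| 7 | 1,3,6,8-tetramethoxy-5H-dibenzo[a,d][7]annulen-5-one | O=C1c2cc(OC)cc(OC)c2C=Cc2cc(OC)cc(OC)c21 | intermediate |
| 8 | 6-hydroxy-1,3,8-trimethoxy-5H-dibenzo[a,d][7]annulen-5-one | O=C1c2cc(OC)cc(OC)c2C=Cc2cc(OC)cc(O)c21 | intermediate |
| 9 | 4-methoxybenzyl chloride | COc1ccc(CCl)cc1 | starting material |
| 10 | 1,3,8-trimethoxy-6-[(4-methoxyphenyl)methoxy]-5H-dibenzo[a,d][7]annulen-5-one | O=C1c2cc(OC)cc(OC)c2C=Cc2cc(OC)cc(OCc3ccc(OC)cc3)c21 | intermediate |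
| 11 | hydrazone of 10 | NN=C1c2cc(OC)cc(OC)c2C=Cc2cc(OC)cc(OCc3ccc(OC)cc3)c21 | intermediate |
| 12 | 5-diazo-1,3,8-trimethoxy-6-[(4-methoxyphenyl)methoxy]-5H-dibenzo[a,d][7]annulene | [N-]=[N+]=C1c2cc(OC)cc(OC)c2C=Cc2cc(OC)cc(OCc3ccc(OC)cc3)c21 | intermediate |
| 13 | (2R,3S)-cis tetracyclic Ca=Cb alkene, tetramethyl ether | C1=Cc2cc(OC)cc3c2[C@H](c2cc(OC)cc(OC)c21)[C@H](c1ccc(OC)cc1)O3 | intermediate |
| 14 | anisole | COc1ccccc1 | starting material |
| 15 | ampelopsin B pentamethyl ether (2S,3S,CaS) | COc1ccc([C@@H]2Cc3cc(OC)cc4c3[C@H](c3cc(OC)cc(OC)c32)[C@@H](c2ccc(OC)cc2)O4)cc1 | intermediate |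
| 16 | ampelopsin B | Oc1ccc([C@@H]2Cc3cc(O)cc4c3[C@H](c3cc(O)cc(O)c32)[C@@H](c2ccc(O)cc2)O4)cc1 | target |

## Step count

- Total steps: 12.
- Longest linear sequence: 12, from 1. Compounds 3, 9 and 14 are purchased and enter directly.

## Three steps most likely to fail

1. **Step 10.** The cyclic carbene may be sluggish because of tropylium-type stabilisation, may form azine, or may give low ee. It also depends on the hindered hydrazone of step 8 forming at all.
   - Fallback: abandon carbene chemistry. Reduce 8 with NaBH4 to the o-hydroxy diarylcarbinol and generate the ring-embedded o-quinone methide.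
   - Then carry out a [4+1] annulation with the ylide of an enantiopure isothiocineole-type 4-methoxybenzylsulfonium salt.
   - This gives the trans-dihydrobenzofuran directly and bypasses steps 7–10.

2. **Step 11.** Possible problems are alkene oligomerisation, capture of the opened C2 cation by anisole, hydride-transfer isomerisation to the benzofuran, and the fact that the facial selectivity is only a prediction. Because Ca is set before the slower C2 equilibration, any C3 leakage would give separable diastereomers rather than a loss of ee.
   - Fallback: switch from cationic to organometallic arylation with a Pd-catalysed reductive Heck hydroarylation using 4-iodoanisole and formate.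
   - Syn-carbopalladation occurs on the same convex face, with aryl going to the more electrophilic Ca.
   - The cyclic cis-stilbene has no syn β-H, so the alkyl–Pd is reduced.
   - The conditions are non-acidic, and C2 epimerisation is then done separately.

3. **Step 12.** Fivefold BBr3 demethylation next to an ionisable dihydrofuran may cause decomposition.
   - Fallback: change the protecting-group plan at the robust achiral stage. Exhaustively demethylate 7 and benzylate the three non-chelated phenols.
   - Alkylate the chelated phenol with 4-(benzyloxy)benzyl chloride and run steps 8–11 with benzyl phenyl ether as the arene.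
   - Finish by hydrogenolysis (H2, Pd/C) instead of Lewis-acid ether cleavage.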